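(The data stem from a simulated flask with constants of no real substance; noise was put on by code.)

Start with the equation.

| setting | grey | ochre | teal | violet |
|---|---|---|---|---|
| Sub | 1.00 M | 1.00 M | 0.500 M | 1.00 M |
| Rgt | 1.00 M | 0.500 M | 1.00 M | 0.220 M |
| time |  |  |  | 59 min |

| grey run: time / min | grey run: [Prd] / M | ochre run: time / min | ochre run: [Prd] / M | teal run: time / min | teal run: [Prd] / M |
|---|---|---|---|---|---|
| 2.1 | 0.126 | 2.1 | 0.037 | 2.1 | 0.078 |
| 6.4 | 0.279 | 6.4 | 0.092 | 6.4 | 0.187 |
| 12 | 0.406 | 12 | 0.140 | 12 | 0.272 |
| 19 | 0.504 | 19 | 0.196 | 19 | 0.347 |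
| 28 | 0.581 | 28 | 0.236 | 28 | 0.398 |
| 37 | 0.630 | 37 | 0.271 | 37 | 0.425 |
| 48 | 0.675 | 48 | 0.290 | 48 | 0.458 |
| 59 | 0.708 | 59 | 0.313 | 59 | 0.468 |

(standard deviation of a reading: 0.003 M)

1. apparent order in [Rgt] of the starting rate, round the charge of the grey run (the rate where two percent of its Sub have turned into Prd)
2. apparent order in [Sub] of the starting rate, round the charge of the grey run (the rate where two percent of its Sub have turned into Prd) (one fixed amount of Prd, the same in the runs compared)
3. Prd in the violet run at 59 min, as a share of the Sub charged
4. which of these the readings show (the product decays / the substrate pairs with itself / the product binds the second partner)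

- Overall: Sub + Rgt -> Prd.
- Constant volume, constant temperature.
- A reading of a species includes what of it is bound.
- "The second partner" is Rgt.
- An order is taken over about fifteen percent of the charge, up and down.

Sub and Rgt each enter the equation once, yet the two numbers I read near the start do not match it. At 2.1 min grey, with 1.00 M of Rgt and 1.00 M of Sub, has made 0.126 M of Prd. Ochre, with 0.500 M of Rgt, has made 0.037 M, and teal, with 0.500 M of Sub, has made 0.078 M.

The clash goes once I separate two things: the equation balances amounts, while an order reads the rate. Taking Prd over time at that first reading as the rate, across these wider steps I get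

order in [Rgt] = 1.77, order in [Sub] = 0.692.

So the rate follows [Rgt] nearer the second power than the first, though each Prd uses one Rgt. I read the order in [Sub], below one, as part of the charged Sub not counting.

Rgt is the limiting reagent in violet, 0.220 M against 1.00 M of Sub, so I carry one quantity: the pseudo-second-order constant κ, the rate over [Rgt]·[Rgt] at 1.00 M of Sub. I read it from ochre, which has that Sub charge, at 6.4 min, where [Rgt] is the charge 0.500 M less the 0.092 M of Prd made:

κ = (1/[Rgt] − 1/0.500 M)/6.4 min = 0.0705 M⁻¹ min⁻¹

1/[Rgt] at 59 min = 1/0.220 M + κ·59 min, so [Rgt] = 0.115 M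

This gives violet 10.5% Prd. The same line gives ochre 0.338 M at 59 min, against a reading of 0.313 M.

The forecast gives an order in [Rgt] of 1.9, above mine, an order in [Sub] of 0.65, below mine, and 10.3% for violet, within 8.5% to 12.5%. It names the substrate pairs with itself: “That argues against product inhibition and for Sub being tied up with itself at high charge.”

The flask gives 2.0, 0.69, 10.3% and the substrate pairs with itself.

    Sub + 2 Rgt → Prd + Rgt (0.1386 M⁻² min⁻¹)
    2 Sub ⇌ Sub2, settled at all times (0.9530 M⁻¹)

Sub2 holds the order in [Sub] down: the grey comparison gives 0.69 as it stands and 1.0 without the pairing. Dividing κ by k1 gives 0.508 M, the Sub that κ counts out of 1.00 M charged. With the whole violet charge counted, κ becomes 0.139 M⁻¹ min⁻¹; the same line then gives 14.2% Prd, and the violet run without Sub2 gives 13.7%.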